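**Plan**

1. Numbering follows the xanthane skeleton. The hydroxylated half is C1–C15 (lactone O on C8, lactone carbons C11–C13 on C7, methyl on C10, side chain C2–C4 on C1); the spiro-lactone half is primed.
2. Retrosynthesis cuts, in order: the C1–OH bond (dienolate oxygenation); C3–C11' and C5–C13' (Diels–Alder), which turns both halves into one monomer 15; in 15 the exocyclic C11=C13 and the lactone bond C7–C11 (carbenoid C–H insertion/olefination), giving cycloheptenol 10; C1=C5 and C2=C3 (enyne metathesis/cross metathesis); C10–C11-type bonds of the acyclic chain (epoxide opening, methylation).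
3. Forward order of rings: a temporary α-methyl-γ-lactone (carries C8 and C10, opened again in steps 3–4) → cycloheptene with the dienone → α-methylene-γ-lactone closed at C7–C11 → cyclohexene and spiro centre by dimerisation → C1 hydroxyl.
4. Stereochemistry: C8/C8' come from epoxide 1; C10/C10' from trans alkylation of the lactone enolate; C7/C7' from insertion into the equatorial C7–H with retention; C5 and C11' from the carbonyl-exo Diels–Alder on the H-7' face of the lactone and the diene face cis to the C10 methyl; C1 from oxygenation on the H-5 face.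
5. Enabling feature: the equatorial C7–H of the cycloheptene ring lies β to the C8 ester oxygen (1,5 to the carbenoid carbon) and is flanked only by C6H2, whereas its counterpart C9–H2 abuts the methyl-bearing C10. Both lactone/cycloheptene halves are the same monomer, so the one ring closure serves the target twice.

Key step: step 8

Remark: epoxide 1 is taken as the commercial single enantiomer; both lactone-bearing halves of the target have the same (7S,8R,10S) configuration, so monomer 15 is made once and used twice.

**Route**

Step 1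
Reactants: 1 (S)-2-(but-3-en-1-yl)oxirane; 2 acetic acid
Product: 4 (S)-5-(but-3-en-1-yl)oxolan-2-one, via (S)-4-hydroxyoct-7-enoic acid 3 (not isolated)
Conditions: 2, LiN(iPr)2 (2.2 equiv), THF–DMPU, 0 to 45 °C; then 1, 45 °C; aq. HCl; TsOH (cat.), toluene, 80 °C
Reagents that add atoms: none
Why: The dilithio dianion of acetic acid opens the terminal epoxide at its CH2 carbon (SN2, carboxylic acid dianion–epoxide opening), leaving the C8 stereocenter untouched, and the γ-hydroxy acid 3 lactonises under acid.

Step 2
Reactants: 4 (S)-5-(but-3-en-1-yl)oxolan-2-one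
Product: 5 (3S,5S)-5-(but-3-en-1-yl)-3-methyloxolan-2-one (trans)
Conditions: LiN(iPr)2, THF, −78 °C; MeI, −78 to −40 °C
Reagents that add atoms: iodomethane, CI
Why: Diastereoselective alkylation of the lactone lithium enolate should take place on the face opposite the C5 butenyl group, which sets the (3S) methyl centre (later C10) trans to the side chain.

Step 3
Reactants: 5 (3S,5S)-5-(but-3-en-1-yl)-3-methyloxolan-2-one
Product: 6 (3S,5S)-5-(but-3-en-1-yl)-3-methyloxolan-2-ol (lactol, anomer mixture)
Conditions: iBu2AlH (1.1 equiv), CH2Cl2, −78 °C; aq. potassium sodium tartrate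
Reagents that add atoms: none
Why: iBu2AlH at −78 °C stops at the aluminium hemiacetal, the standard half-reduction of a γ-lactone to its lactol, without touching the alkene or the α-stereocenter.

Step 4
Reactants: 6 (3S,5S)-5-(but-3-en-1-yl)-3-methyloxolan-2-ol
Product: 7 (5S,7S)-7-methylnon-1-en-8-yn-5-ol
Conditions: dimethyl (1-diazo-2-oxopropyl)phosphonate, K2CO3, MeOH, 0 °C to rt
Reagents that add atoms: dimethyl (1-diazo-2-oxopropyl)phosphonate, CC(=O)C(=[N+]=[N-])P(=O)(OC)OC
Why: The open hydroxy aldehyde form of lactol 6 undergoes Seyferth–Gilbert homologation with the Ohira–Bestmann reagent under K2CO3/MeOH, mild enough to keep the α-methyl stereocenter, and the temporary lactone ring is thereby opened for good.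

Step 5
Reactants: 7 (5S,7S)-7-methylnon-1-en-8-yn-5-ol; 8 but-3-en-2-one (methyl vinyl ketone)
Product: 10 (1S,3S)-3-methyl-4-[(1E)-3-oxobut-1-en-1-yl]cyclohept-4-en-1-ol, via ring diene 9 (not isolated)
Conditions: 8 (5 equiv), second-generation Hoveyda–Grubbs catalyst RuCl2(H2IMes)(=CH-C6H4-2-OiPr) (10 mol%), CH2Cl2, 40 °C
Reagents that add atoms: none
Why: Ring-closing enyne metathesis (exo mode) of the 1,8-enyne builds the cycloheptene with its C1 vinyl group, and cross metathesis of that vinyl group with methyl vinyl ketone in the same flask should give the (E)-dienone, the free alcohol and the trisubstituted ring alkene being tolerated.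

Step 6
Reactants: 10 (1S,3S)-3-methyl-4-[(1E)-3-oxobut-1-en-1-yl]cyclohept-4-en-1-ol; 11 2-(diethoxyphosphoryl)acetic acid
Product: 12 (1S,3S)-3-methyl-4-[(1E)-3-oxobut-1-en-1-yl]cyclohept-4-en-1-yl 2-(diethoxyphosphoryl)acetate
Conditions: DCC, DMAP (cat.), CH2Cl2, 0 °C to rt
Reagents that add atoms: none
Why: Steglich esterification attaches the carbene precursor to O-8 under neutral conditions with retention at C8.

Step 7
Reactants: 12 (1S,3S)-3-methyl-4-[(1E)-3-oxobut-1-en-1-yl]cyclohept-4-en-1-yl 2-(diethoxyphosphoryl)acetate
Product: 13 (1S,3S)-3-methyl-4-[(1E)-3-oxobut-1-en-1-yl]cyclohept-4-en-1-yl 2-diazo-2-(diethoxyphosphoryl)acetate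
Conditions: 4-acetamidobenzenesulfonyl azide, DBU, MeCN, 0 °C
Reagents that add atoms: 4-acetamidobenzenesulfonyl azide, CC(=O)Nc1ccc(cc1)S(=O)(=O)N=[N+]=[N-]
Why: Regitz diazo transfer to the doubly activated methylene, which is far more acidic than any position of the dienone, gives the acceptor/acceptor diazo ester.

Step 8
Reactants: 13 (1S,3S)-3-methyl-4-[(1E)-3-oxobut-1-en-1-yl]cyclohept-4-en-1-yl 2-diazo-2-(diethoxyphosphoryl)acetate
Product: 15 (3aS,7S,8aR)-7-methyl-3-methylidene-6-[(1E)-3-oxobut-1-en-1-yl]-3,3a,4,7,8,8a-hexahydro-2H-cyclohepta[b]furan-2-one (xanthanolide monomer), via trans-fused phosphono lactone 14 (not isolated)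
Conditions: Rh2(O2CC7H15)4 (2 mol%), CH2Cl2, 40 °C, slow addition of 13; then K2CO3, 37% aq. HCHO, THF, 0 °C to rt
Reagents that add atoms: formaldehyde, C=O
Why: The rhodium carbenoid formed from 13 by loss of N2 inserts in a concerted, asynchronous (hydride-transfer-like) step into the equatorial C7–H bond, which lies 1,5 to the carbenoid carbon, and so forges C7–C11 with retention at C7; the closest known reaction type is the one-pot C–H insertion/Horner–Wadsworth–Emmons olefination of α-diazo-α-(diethoxyphosphoryl)acetates of cycloalkanols. The only ring closed is the γ-lactone (O–C12–C11–C7–C8), by 1,5-C–H insertion through a five-membered cyclic transition state. C7 is the new stereocenter that stays: in the chair-like cycloheptene the C8 ester oxygen and the C10 methyl group are both equatorial, the carbenoid reaches the equatorial C7–H and the lactone should therefore be trans-fused (7S), while the C11 stereocenter of 14 is erased by the olefination. The step needs site selectivity for C7–H over the other β-methylene C9–H2 and over cis closure, and chemoselectivity over cyclopropanation or ylide formation. C9 is flanked by the branched C10 (equatorial methyl, sp2 C1 with the side chain) whereas C7 is flanked by a plain CH2, the dienone alkenes are electron-poor and out of reach of the tethered electrophilic carbenoid, and five-membered closure is the kinetically preferred ring size. The phosphoryl group that stabilises the diazo compound then serves for the olefination with formaldehyde and leaves as diethyl phosphate.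

Step 9
Reactants: 15 xanthanolide monomer (two molecules, one as diene and one as dienophile)
Product: 16 Diels–Alder dimer (β,γ-unsaturated ketone: C1=C2 alkene, acetyl on C3, new bonds C3–C11' and C5–C13', spiro centre C11')
Conditions: toluene (2 M), BHT (cat.), 100 °C, Ar, dark
Reagents that add atoms: none
Why: Thermal [4+2] cycloaddition (Diels–Alder dimerisation) joins the C5=C1–C2=C3 diene of one molecule to the exocyclic C11'=C13' alkene of a second: the acyl-bearing terminus C3 should bond to the substituted carbon C11' (ortho rule), the s-cis-locked α-methylene lactone should react through the carbonyl-exo transition state on its H-7' face (anti to C6'), and C13' should add to C5 on the diene face cis to the C10 methyl and trans to the C7–C11 bond (anti to the pseudoaxial allylic C6–H), which sets C5, C11' and the transient C3.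

Step 10
Reactants: 16 Diels–Alder dimer
Product: 18 CNP0168949.4 (target), via C1 hydroperoxide 17 (not isolated)
Conditions: O2 (1 atm), DBU (0.5 equiv), MeCN, 0 °C; then P(OEt)3
Reagents that add atoms: dioxygen, O=O
Why: DBU removes the doubly activated C3–H (α to the ketone and allylic), O2 should add to the γ-carbon C1 of the dienolate on the H-5 face, anti to the C10 methyl (vinylogous enolate oxygenation), and P(OEt)3 reduces hydroperoxide 17 to the tertiary alcohol with the alkene now conjugated at C2=C3; both C3 epimers and any conjugated isomer converge on the same dienolate.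

**Compound list**

1 | (S)-2-(but-3-en-1-yl)oxirane | C=CCC[C@H]1CO1 | starting material
2 | acetic acid | CC(O)=O | starting material
3 | (S)-4-hydroxyoct-7-enoic acid | OC(=O)CC[C@@H](O)CCC=C | intermediate
4 | (S)-5-(but-3-en-1-yl)oxolan-2-one | O=C1CC[C@H](CCC=C)O1 | intermediate
5 | (3S,5S)-5-(but-3-en-1-yl)-3-methyloxolan-2-one | C[C@H]1C[C@H](CCC=C)OC1=O | intermediate
6 | (3S,5S)-5-(but-3-en-1-yl)-3-methyloxolan-2-ol (anomer mixture) | C[C@H]1C[C@H](CCC=C)OC1O | intermediate
7 | (5S,7S)-7-methylnon-1-en-8-yn-5-ol | O[C@@H](CCC=C)C[C@H](C)C#C | intermediate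
8 | but-3-en-2-one | CC(=O)C=C | starting material
9 | (1S,3S)-4-ethenyl-3-methylcyclohept-4-en-1-ol | O[C@@H]1C[C@H](C)C(C=C)=CCC1 | intermediate
10 | (1S,3S)-3-methyl-4-[(1E)-3-oxobut-1-en-1-yl]cyclohept-4-en-1-ol | O[C@@H]1C[C@H](C)C(/C=C/C(C)=O)=CCC1 | intermediate
11 | 2-(diethoxyphosphoryl)acetic acid | OC(=O)CP(=O)(OCC)OCC | starting material
12 | (1S,3S)-3-methyl-4-[(1E)-3-oxobut-1-en-1-yl]cyclohept-4-en-1-yl 2-(diethoxyphosphoryl)acetate | CCOP(=O)(OCC)CC(=O)O[C@@H]1C[C@H](C)C(/C=C/C(C)=O)=CCC1 | intermediate
13 | (1S,3S)-3-methyl-4-[(1E)-3-oxobut-1-en-1-yl]cyclohept-4-en-1-yl 2-diazo-2-(diethoxyphosphoryl)acetate | CCOP(=O)(OCC)C(=[N+]=[N-])C(=O)O[C@@H]1C[C@H](C)C(/C=C/C(C)=O)=CCC1 | intermediate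
14 | diethyl {7-methyl-2-oxo-6-[(1E)-3-oxobut-1-en-1-yl]-3,3a,4,7,8,8a-hexahydro-2H-cyclohepta[b]furan-3-yl}phosphonate, trans-fused, ring stereocenters as in 15, both C3 epimers | CCOP(=O)(OCC)C1C(=O)O[C@@H]2C[C@H](C)C(/C=C/C(C)=O)=CC[C@@H]12 | intermediate
15 | (3aS,7S,8aR)-7-methyl-3-methylidene-6-[(1E)-3-oxobut-1-en-1-yl]-3,3a,4,7,8,8a-hexahydro-2H-cyclohepta[b]furan-2-one | C=C1C(=O)O[C@@H]2C[C@H](C)C(/C=C/C(C)=O)=CC[C@@H]12 | intermediate
16 | Diels–Alder dimer of 15 (C1=C2 alkene, C3 acetyl with H-3 cis to H-5, spiro C11') | C=C1C(=O)O[C@@H]2C[C@H](C)C3=C[C@H](C(C)=O)[C@]4(C[C@@H]3C[C@@H]12)C(=O)O[C@@H]1C[C@H](C)C(/C=C/C(C)=O)=CC[C@H]14 | intermediate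
17 | C1 hydroperoxide of the target | C=C1C(=O)O[C@@H]2C[C@H](C)[C@]3(OO)C=C(C(C)=O)[C@]4(C[C@@H]3C[C@@H]12)C(=O)O[C@@H]1C[C@H](C)C(/C=C/C(C)=O)=CC[C@H]14 | intermediate
18 | CNP0168949.4 | C=C1C(=O)O[C@@H]2C[C@H](C)[C@]3(O)C=C(C(C)=O)[C@]4(C[C@@H]3C[C@@H]12)C(=O)O[C@@H]1C[C@H](C)C(/C=C/C(C)=O)=CC[C@H]14 | target

**Step count and risks**

Total steps: 10. Longest linear sequence: 10 steps (from 1).

Step 8. What may go wrong: the carbenoid may not distinguish the two methylene groups that flank C8 (insertion at C9–H instead of C7–H), may insert into the axial C7–H (cis-fused ring), or may dimerise. Fallback: conjugate addition in place of C–H insertion, setting out from hydroxy dienone 10 and returning at phosphono lactone 14. Compound 10 is silylated twice with tBuMe2SiOTf/Et3N, at the alcohol and, through the vinylogous C6 position, at the ketone, to give bis-silyl trienol ether F1. Saegusa–Ito oxidation with Pd(OAc)2 (1 equiv) in MeCN desaturates C6–C7 to silyloxy trienone F2, in which C7 is the single terminus of the extended acceptor. The sodium salt of triethyl phosphonoacetate (NaH, THF) should add 1,8 at C7 anti to the C8 silyl ether, and protonation into conjugation gives adduct F3. HF·pyridine frees the C8 hydroxyl, which lactonises on the ethyl ester to 14; the olefination half of step 8 (K2CO3, aq. HCHO) then gives 15.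

Step 9. What may go wrong: cycloaddition between an electron-poor diene and an electron-poor dienophile may be sluggish, and material may be lost to hetero-Diels–Alder reaction through the enone, to the enone acting as dienophile, or to addition on the other diene face. Fallback: raise the diene energy by masking the ketone, setting out from 15 and returning at 16. Compound 15 with 1,2-bis(trimethylsilyloxy)ethane and Me3SiOTf (cat.) in CH2Cl2 at −78 °C gives dioxolane monomer F4, whose diene is no longer conjugated with a carbonyl and pairs in the normal-demand sense with the α-methylene lactone of a second molecule. Heating F4 (toluene, 80 °C) should give bis-dioxolane dimer F5 with the same ortho and carbonyl-exo sense, and PPTS in acetone–water releases 16.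

Step 10. What may go wrong: oxygenation of the dienolate on the wrong face or at C3, or base-induced isomerisation of the exocyclic methylene of the lactone. Fallback: epoxidation and elimination in place of enolate oxygenation, setting out from 16 and returning at 18. Dimethyldioxirane (acetone, 0 °C) should epoxidise the only electron-rich alkene, the trisubstituted C1=C2, on the H-5 face to give epoxy ketone F6. A catalytic amine base (Et3N, CH2Cl2) then opens the epoxide by E1cB elimination from C3–H and gives the γ-hydroxy enone 18 directly.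

**Further compounds**

F1 | step 8 | bis-silyl trienol ether of 10 (C8 silyl ether; C6=C5, C1=C2 and C3=C4(OSi) alkenes, geometry mixture) | C[C@H]1C[C@@H](O[Si](C)(C)C(C)(C)C)CC=CC1=CC=C(C)O[Si](C)(C)C(C)(C)C
F2 | step 8 | silyloxy trienone (C6=C7 desaturated tert-butyldimethylsilyl ether of 10) | CC(C)(C)[Si](C)(C)O[C@@H]1C[C@H](C)C(/C=C/C(C)=O)=CC=C1
F3 | step 8 | 1,8-adduct: ethyl 2-(diethoxyphosphoryl)-2-{(1R,2R,4S)-2-[(tert-butyldimethylsilyl)oxy]-4-methyl-5-[(1E)-3-oxobut-1-en-1-yl]cyclohept-5-en-1-yl}acetate (C7–C11 bond trans to O-8, C11 epimers) | CCOC(=O)C(P(=O)(OCC)OCC)[C@@H]1CC=C(/C=C/C(C)=O)[C@@H](C)C[C@H]1O[Si](C)(C)C(C)(C)C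
F4 | step 9 | dioxolane (ethylene ketal at C4) of monomer 15 | C=C1C(=O)O[C@@H]2C[C@H](C)C(/C=C/C3(C)OCCO3)=CC[C@@H]12
F5 | step 9 | bis-dioxolane of dimer 16 | C=C1C(=O)O[C@@H]2C[C@H](C)C3=C[C@H](C4(C)OCCO4)[C@]5(C[C@@H]3C[C@@H]12)C(=O)O[C@@H]1C[C@H](C)C(/C=C/C6(C)OCCO6)=CC[C@H]15
F6 | step 10 | 1,2-epoxide of dimer 16 (oxygen on the H-5 face) | C=C1C(=O)O[C@@H]2C[C@H](C)[C@@]34O[C@H]4[C@H](C(C)=O)[C@]5(C[C@@H]3C[C@@H]12)C(=O)O[C@@H]1C[C@H](C)C(/C=C/C(C)=O)=CC[C@H]15
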